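**Retrosynthetic overview**

1. Target ⇐ late epoxidation of the 1(10)-alkene and C8 acylation with (2R,3S)-2,3-dimethyloxirane-2-carboxylic acid (from tiglyl alcohol by Sharpless epoxidation and oxidation).
2. Key disconnection C7–C8: a samarium ketyl radical from a C8 aldehyde adds to C7 of an (acetoxymethyl)butenolide; one step closes the ten-membered ring, sets C7 and C8 and unmasks the α-methylene lactone.
3. Seco-aldehyde ⇐ C3–C4 Nozaki–Hiyama–Kishi union of a (Z)-iodoalkenyl butenolide (C4–C7, C11–C13, C15) with an (E)-aldehyde (C1–C3, C8–C10, C14).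
4. Butenolide ⇐ ring-closing metathesis of an acrylate of a (Z)-iodo dienol (Sharpless kinetic resolution, then hydroalumination/iodination); aldehyde ⇐ carboalumination of a butynyl silyl ether and oxirane opening.
5. Ring order: lactone ring (metathesis) → ten-membered carbocycle (radical) → C1–C10 oxirane.

Assumption: positions use germacrane numbering (ring C1–C10, lactone C11–C13 closed on O6, C14 on C10, C15 on C4), and the numbered starting materials are taken as commercial.

**Route**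

Step 1
Reactants: 1 (E)-2-methylbut-2-en-1-ol
Product: 2 [(2S,3S)-2,3-dimethyloxiran-2-yl]methanol
Conditions: Ti(OiPr)4 (5 mol%), L-(+)-diethyl tartrate (6 mol%), t-BuOOH, CH2Cl2, −20 °C
Reagents that add atoms: tert-butyl hydroperoxide (CC(C)(C)OO)
Why: Sharpless asymmetric epoxidation; the L-(+)-tartrate titanium complex delivers oxygen to the face that gives the (2S,3S) epoxide (same sense as geraniol to its 2S,3S epoxide), and the E alkene keeps the two methyls cis.

Step 2
Reactants: 2 [(2S,3S)-2,3-dimethyloxiran-2-yl]methanol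
Product: 3 (2R,3S)-2,3-dimethyloxirane-2-carboxylic acid
Conditions: RuCl3 (2 mol%), NaIO4, CCl4/MeCN/H2O, 25 °C
Reagents that add atoms: water (O); sodium periodate ([Na+].[O-]I(=O)(=O)=O)
Why: Ruthenium tetroxide oxidation of the primary alcohol to the acid through the aldehyde hydrate leaves the oxirane intact; the change 2S to 2R is a CIP change only.

Step 3
Reactants: 4 2-(bromomethyl)prop-2-enoic acid
Product: 5 2-(acetoxymethyl)prop-2-enoic acid
Conditions: KOAc, AcOH, 60 °C
Reagents that add atoms: potassium acetate (CC(=O)[O-].[K+])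
Why: Allylic substitution of bromide by acetate; direct and allylic-shift attack give the same product.

Step 4
Reactants: 6 prop-2-enal; 7 prop-1-yn-1-ylmagnesium bromide (CH3C≡CMgBr)
Product: 8 rac-hex-1-en-4-yn-3-ol
Conditions: THF, −78 → 0 °C; then H2O
Reagents that add atoms: none
Why: 1,2-Addition of the alkynyl Grignard reagent to the enal at low temperature gives the racemic vinyl alkynyl carbinol.

Step 5
Reactants: 8 rac-hex-1-en-4-yn-3-ol
Product: 9 (3S)-hex-1-en-4-yn-3-ol
Conditions: Ti(OiPr)4 (15 mol%), L-(+)-diisopropyl tartrate (18 mol%), t-BuOOH (0.6 equiv), CH2Cl2, −20 °C, stopped at about 55% conversion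
Reagents that add atoms: none
Why: Sharpless kinetic resolution; with L-(+)-tartrate the 3R enantiomer (spatial analogue of fast-reacting (S)-oct-1-en-3-ol) is epoxidised at the vinyl group and the 3S alcohol is recovered.

Step 6
Reactants: 9 (3S)-hex-1-en-4-yn-3-ol
Product: 11 (3S,4Z)-5-iodohexa-1,4-dien-3-ol, via cyclic sodium alkenylaluminate 10 (not isolated)
Conditions: NaAlH2(OCH2CH2OCH3)2, Et2O, 0 → 25 °C; then I2, −78 °C
Reagents that add atoms: iodine (II)
Why: Alkoxide-directed trans-hydroalumination puts aluminium on the distal alkyne carbon, and iodinolysis with retention gives the Z iodide (iodine cis to the carbinol carbon); C3 is untouched.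

Step 7
Reactants: 11 (3S,4Z)-5-iodohexa-1,4-dien-3-ol; 5 2-(acetoxymethyl)prop-2-enoic acid
Product: 12 (3S,4Z)-5-iodohexa-1,4-dien-3-yl 2-(acetoxymethyl)prop-2-enoate
Conditions: DIC, DMAP (cat.), CH2Cl2, 0 °C
Reagents that add atoms: none
Why: Steglich esterification acylates on oxygen, so the carbinol configuration is retained.

Step 8
Reactants: 12 (3S,4Z)-5-iodohexa-1,4-dien-3-yl 2-(acetoxymethyl)prop-2-enoate
Product: 13 {(5S)-5-[(1Z)-2-iodoprop-1-en-1-yl]-2-oxo-2,5-dihydrofuran-3-yl}methyl acetate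
Conditions: second-generation Grubbs catalyst (5 mol%), toluene, 80 °C
Reagents that add atoms: none
Why: Ring-closing metathesis of the vinyl group with the acrylate forms the butenolide (C6, C7, C11–C13); the trisubstituted iodoalkene does not take part.

Step 9
Reactants: 14 tert-butyl(but-3-yn-1-yloxy)dimethylsilane; 15 oxirane
Product: 18 (3E)-6-(tert-butyldimethylsilyloxy)-4-methylhex-3-en-1-ol, via alkenyldimethylalane 16 (not isolated), via lithium alkenylalanate 17 (not isolated)
Conditions: AlMe3, Cp2ZrCl2 (cat.), CH2Cl2, 0 → 25 °C; n-BuLi, THF, −78 °C; oxirane, −78 → 25 °C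
Reagents that add atoms: trimethylaluminium (C[Al](C)C)
Why: Zirconium-catalysed carboalumination (Negishi) adds methyl and aluminium syn with methyl on the internal carbon, and the alanate opens oxirane with retention at the alkenyl carbon, fixing the 1(10)E geometry.

Step 10
Reactants: 18 (3E)-6-(tert-butyldimethylsilyloxy)-4-methylhex-3-en-1-ol
Product: 19 (3E)-6-(tert-butyldimethylsilyloxy)-4-methylhex-3-enal
Conditions: DMP, pyridine, CH2Cl2, 0 °C
Reagents that add atoms: none
Why: Buffered Dess–Martin oxidation gives the β,γ-unsaturated aldehyde without conjugation; it is used at once.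

Step 11
Reactants: 13 {(5S)-5-[(1Z)-2-iodoprop-1-en-1-yl]-2-oxo-2,5-dihydrofuran-3-yl}methyl acetate; 19 (3E)-6-(tert-butyldimethylsilyloxy)-4-methylhex-3-enal
Product: 20 {(5R)-5-[(1Z,3S,5E)-8-(tert-butyldimethylsilyloxy)-3-hydroxy-2,6-dimethylocta-1,5-dien-1-yl]-2-oxo-2,5-dihydrofuran-3-yl}methyl acetate
Conditions: CrCl2 (4 equiv), NiCl2 (1 mol%), Kishi oxazoline–sulfonamide ligand (antipode that directs Re-face attack), Et3N, THF, 25 °C
Reagents that add atoms: none
Why: Nozaki–Hiyama–Kishi alkenylation; the alkenylchromium keeps the Z geometry and adds to the Re face of the aldehyde under control of the chiral chromium sulfonamide complex to give 3S, while the furanone descriptor changes from 5S to 5R only because iodine is replaced by carbon.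

Step 12
Reactants: 20 {(5R)-5-[(1Z,3S,5E)-8-(tert-butyldimethylsilyloxy)-3-hydroxy-2,6-dimethylocta-1,5-dien-1-yl]-2-oxo-2,5-dihydrofuran-3-yl}methyl acetate; 21 benzaldehyde
Product: 23 (1Z,3S,5E)-1-[(2R)-4-(acetoxymethyl)-5-oxo-2,5-dihydrofuran-2-yl]-8-(tert-butyldimethylsilyloxy)-2,6-dimethylocta-1,5-dien-3-yl benzoate, via benzoyl bromide 22 (not isolated)
Conditions: 21, NBS (1.0 equiv), AIBN (cat.), PhCl, 80 °C; then 20, pyridine, DMAP (cat.), CH2Cl2, 0 °C
Reagents that add atoms: none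
Why: Radical-chain bromination of the formyl C–H gives benzoyl bromide, which acylates the C3 hydroxyl on oxygen under pyridine/DMAP catalysis with retention at C3.

Step 13
Reactants: 23 (1Z,3S,5E)-1-[(2R)-4-(acetoxymethyl)-5-oxo-2,5-dihydrofuran-2-yl]-8-(tert-butyldimethylsilyloxy)-2,6-dimethylocta-1,5-dien-3-yl benzoate
Product: 24 (1Z,3S,5E)-1-[(2R)-4-(acetoxymethyl)-5-oxo-2,5-dihydrofuran-2-yl]-8-hydroxy-2,6-dimethylocta-1,5-dien-3-yl benzoate
Conditions: HF·pyridine, pyridine, THF, 0 °C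
Reagents that add atoms: none
Why: Fluoride cleavage of the primary silyl ether under buffered, non-basic conditions spares the esters and the epimerisable C6.

Step 14
Reactants: 24 (1Z,3S,5E)-1-[(2R)-4-(acetoxymethyl)-5-oxo-2,5-dihydrofuran-2-yl]-8-hydroxy-2,6-dimethylocta-1,5-dien-3-yl benzoate
Product: 25 (1Z,3S,5E)-1-[(2R)-4-(acetoxymethyl)-5-oxo-2,5-dihydrofuran-2-yl]-2,6-dimethyl-8-oxoocta-1,5-dien-3-yl benzoate
Conditions: DMP, pyridine, CH2Cl2, 0 °C
Reagents that add atoms: none
Why: Dess–Martin oxidation gives the C8 aldehyde, which is cyclised without storage.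

Step 15
Reactants: 25 (1Z,3S,5E)-1-[(2R)-4-(acetoxymethyl)-5-oxo-2,5-dihydrofuran-2-yl]-2,6-dimethyl-8-oxoocta-1,5-dien-3-yl benzoate
Product: 26 (1(10)E,3S,4Z,6R,7R,8R)-3-(benzoyloxy)-8-hydroxygermacra-1(10),4,11(13)-trien-12,6-olide
Conditions: SmI2 (2.5 equiv), THF, 25 °C, slow addition of 25 (final 2 mM); then aq. NH4Cl, −20 °C
Reagents that add atoms: none
Why: Proposed new method: SmI2 reduces the aldehyde to a samarium ketyl radical that adds to C7 (β-carbon) of the butenolide, and the resulting lactone radical is reduced to the trivalent samarium enolate, which expels acetate (E1cB) to leave the exocyclic methylene (closest known types: SmI2 ketyl–olefin cyclisation onto enoates and β-acyloxy elimination from samarium enolates); H6 lies in the plane of the 4Z alkene (allylic 1,3-strain), which turns the butenolide face anti to C5 toward the tether (6,7-trans, 7R), and the samarium-bound ketyl oxygen is held syn to the ring oxygen O6 with C9 anti to C11 (8R).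

Step 16
Reactants: 26 (1(10)E,3S,4Z,6R,7R,8R)-3-(benzoyloxy)-8-hydroxygermacra-1(10),4,11(13)-trien-12,6-olide; 3 (2R,3S)-2,3-dimethyloxirane-2-carboxylic acid
Product: 28 (1(10)E,3S,4Z,6R,7R,8R)-3-(benzoyloxy)-8-{[(2R,3S)-2,3-dimethyloxirane-2-carbonyl]oxy}germacra-1(10),4,11(13)-trien-12,6-olide, via mixed Yamaguchi anhydride 27 (not isolated)
Conditions: 3, 2,4,6-trichlorobenzoyl chloride, Et3N, THF, 25 °C; then 26, DMAP, toluene, 25 °C
Reagents that add atoms: none
Why: Yamaguchi esterification acylates the hindered C8 hydroxyl on oxygen (retention at C8), and the acid has no enolisable stereocentre.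

Step 17
Reactants: 28 (1(10)E,3S,4Z,6R,7R,8R)-3-(benzoyloxy)-8-{[(2R,3S)-2,3-dimethyloxirane-2-carbonyl]oxy}germacra-1(10),4,11(13)-trien-12,6-olide
Product: 29 (1R,3S,4Z,6R,7R,8R,10R)-3-(benzoyloxy)-1,10-epoxy-8-{[(2R,3S)-2,3-dimethyloxirane-2-carbonyl]oxy}germacra-4,11(13)-dien-12,6-olide
Conditions: mCPBA (1.05 equiv), CH2Cl2, 0 °C
Reagents that add atoms: 3-chloroperoxybenzoic acid (OOC(=O)c1cccc(Cl)c1)
Why: Prilezhaev epoxidation takes only the electron-rich 1(10)-alkene (the 4Z alkene carries two allylic acyloxy groups, the methylene lactone is electron-poor) and, as with other germacranolide 1(10)-alkenes, attacks the outer face of the ring to give the 1R,10R oxirane.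

**Compound list**

1 | (E)-2-methylbut-2-en-1-ol | C/C=C(\C)CO | starting material
2 | [(2S,3S)-2,3-dimethyloxiran-2-yl]methanol | OC[C@]1(C)O[C@H]1C | intermediate
3 | (2R,3S)-2,3-dimethyloxirane-2-carboxylic acid | OC(=O)[C@]1(C)O[C@H]1C | intermediate
4 | 2-(bromomethyl)prop-2-enoic acid | OC(=O)C(=C)CBr | starting material
5 | 2-(acetoxymethyl)prop-2-enoic acid | CC(=O)OCC(=C)C(=O)O | intermediate
6 | prop-2-enal | C=CC=O | starting material
7 | prop-1-yn-1-ylmagnesium bromide | CC#C[Mg]Br | starting material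
8 | rac-hex-1-en-4-yn-3-ol | C=CC(O)C#CC | intermediate
9 | (3S)-hex-1-en-4-yn-3-ol | C=C[C@@H](C#CC)O | intermediate
10 | cyclic sodium alkenylaluminate (sodium bis(2-methoxyethoxy)aluminate bridging O3 and C5 of (3S,4Z)-hexa-1,4-dien-3-ol) | [Na+].C=C[C@H]1C=C(C)[Al-](OCCOC)(OCCOC)O1 | intermediate
11 | (3S,4Z)-5-iodohexa-1,4-dien-3-ol | C=C[C@@H](/C=C(/C)I)O | intermediate
12 | (3S,4Z)-5-iodohexa-1,4-dien-3-yl 2-(acetoxymethyl)prop-2-enoate | C=C[C@@H](/C=C(/C)I)OC(=O)C(=C)COC(C)=O | intermediate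
13 | {(5S)-5-[(1Z)-2-iodoprop-1-en-1-yl]-2-oxo-2,5-dihydrofuran-3-yl}methyl acetate | CC(=O)OCC1=C[C@@H](/C=C(/C)I)OC1=O | intermediate
14 | tert-butyl(but-3-yn-1-yloxy)dimethylsilane (but-3-yn-1-ol silyl ether) | C#CCCO[Si](C)(C)C(C)(C)C | starting material
15 | oxirane | C1CO1 | starting material
16 | [(1E)-4-(tert-butyldimethylsilyloxy)-2-methylbut-1-en-1-yl]dimethylalane | C/C(=C\[Al](C)C)CCO[Si](C)(C)C(C)(C)C | intermediate
17 | lithium butyl[(1E)-4-(tert-butyldimethylsilyloxy)-2-methylbut-1-en-1-yl]dimethylalanate | [Li+].CCCC[Al-](C)(C)/C=C(\C)CCO[Si](C)(C)C(C)(C)C | intermediate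
18 | (3E)-6-(tert-butyldimethylsilyloxy)-4-methylhex-3-en-1-ol | OCC/C=C(\C)CCO[Si](C)(C)C(C)(C)C | intermediate
19 | (3E)-6-(tert-butyldimethylsilyloxy)-4-methylhex-3-enal | O=CC/C=C(\C)CCO[Si](C)(C)C(C)(C)C | intermediate
20 | {(5R)-5-[(1Z,3S,5E)-8-(tert-butyldimethylsilyloxy)-3-hydroxy-2,6-dimethylocta-1,5-dien-1-yl]-2-oxo-2,5-dihydrofuran-3-yl}methyl acetate | CC(=O)OCC1=C[C@@H](/C=C(/C)[C@@H](O)C/C=C(\C)CCO[Si](C)(C)C(C)(C)C)OC1=O | intermediate
21 | benzaldehyde | O=Cc1ccccc1 | starting material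
22 | benzoyl bromide | O=C(Br)c1ccccc1 | intermediate
23 | (1Z,3S,5E)-1-[(2R)-4-(acetoxymethyl)-5-oxo-2,5-dihydrofuran-2-yl]-8-(tert-butyldimethylsilyloxy)-2,6-dimethylocta-1,5-dien-3-yl benzoate | CC(=O)OCC1=C[C@@H](/C=C(/C)[C@@H](OC(=O)c2ccccc2)C/C=C(\C)CCO[Si](C)(C)C(C)(C)C)OC1=O | intermediate
24 | (1Z,3S,5E)-1-[(2R)-4-(acetoxymethyl)-5-oxo-2,5-dihydrofuran-2-yl]-8-hydroxy-2,6-dimethylocta-1,5-dien-3-yl benzoate | CC(=O)OCC1=C[C@@H](/C=C(/C)[C@@H](OC(=O)c2ccccc2)C/C=C(\C)CCO)OC1=O | intermediate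
25 | (1Z,3S,5E)-1-[(2R)-4-(acetoxymethyl)-5-oxo-2,5-dihydrofuran-2-yl]-2,6-dimethyl-8-oxoocta-1,5-dien-3-yl benzoate | CC(=O)OCC1=C[C@@H](/C=C(/C)[C@@H](OC(=O)c2ccccc2)C/C=C(\C)CC=O)OC1=O | intermediate
26 | (1(10)E,3S,4Z,6R,7R,8R)-3-(benzoyloxy)-8-hydroxygermacra-1(10),4,11(13)-trien-12,6-olide | C=C1C(=O)O[C@@H]2/C=C(/C)[C@@H](OC(=O)c3ccccc3)C/C=C(\C)C[C@@H](O)[C@@H]12 | intermediate
27 | (2R,3S)-2,3-dimethyloxirane-2-carboxylic 2,4,6-trichlorobenzoic anhydride | O=C(OC(=O)[C@]1(C)O[C@H]1C)c1c(Cl)cc(Cl)cc1Cl | intermediate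
28 | (1(10)E,3S,4Z,6R,7R,8R)-3-(benzoyloxy)-8-{[(2R,3S)-2,3-dimethyloxirane-2-carbonyl]oxy}germacra-1(10),4,11(13)-trien-12,6-olide | C=C1C(=O)O[C@@H]2/C=C(/C)[C@@H](OC(=O)c3ccccc3)C/C=C(\C)C[C@@H](OC(=O)[C@]3(C)O[C@H]3C)[C@@H]12 | intermediate
29 | (1R,3S,4Z,6R,7R,8R,10R)-3-(benzoyloxy)-1,10-epoxy-8-{[(2R,3S)-2,3-dimethyloxirane-2-carbonyl]oxy}germacra-4,11(13)-dien-12,6-olide | C=C1C(=O)O[C@@H]2/C=C(/C)[C@@H](OC(=O)c3ccccc3)C[C@H]3O[C@]3(C)C[C@@H](OC(=O)[C@]3(C)O[C@H]3C)[C@@H]12 | target

**Summary**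

Total steps: 17. Longest linear sequence: 12 steps (steps 4 to 8, then 11 to 17).

Steps most likely to fail, each with a fallback:

Step 15 (samarium ketyl macrocyclisation). Closure of a ten-membered ring competes with pinacol coupling and simple reduction, and the C8 configuration rests on chelation. The fallback sets out from 25 and comes back at 26. If the cyclisation of 25 gives mainly the C8 epimer (1(10)E,3S,4Z,6R,7R,8S)-3-(benzoyloxy)-8-hydroxygermacra-1(10),4,11(13)-trien-12,6-olide F1, C8 is reset by a polar oxidation–reduction instead of in the radical step. DMP oxidises the epimer to the ketone (1(10)E,3S,4Z,6R,7S)-3-(benzoyloxy)-8-oxogermacra-1(10),4,11(13)-trien-12,6-olide F2. NaBH4 with CeCl3·7H2O at −78 °C then delivers hydride to the exposed outer face of the ring ketone, which places the hydroxyl on the lactone side and gives the 8R alcohol 26.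

Step 11 (ligand-controlled Nozaki–Hiyama–Kishi coupling). The chiral chromium complex may give only modest selectivity with this hindered 2-iodoalkene. The fallback sets out from 13 and 19 and comes back at 20. The coupling is run without ligand (CrCl2, NiCl2 cat., DMSO) to give 20 mixed with its C3 epimer {(5R)-5-[(1Z,3R,5E)-8-(tert-butyldimethylsilyloxy)-3-hydroxy-2,6-dimethylocta-1,5-dien-1-yl]-2-oxo-2,5-dihydrofuran-3-yl}methyl acetate F3. The mixture is oxidised with DMP to the enone {(5R)-5-[(1Z,5E)-8-(tert-butyldimethylsilyloxy)-2,6-dimethyl-3-oxoocta-1,5-dien-1-yl]-2-oxo-2,5-dihydrofuran-3-yl}methyl acetate F4. The enone is reduced with (R)-2-methyl-CBS-oxazaborolidine and catecholborane at −78 °C (alkenyl group as the large substituent), which gives the 3S alcohol 20.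

Step 17 (substrate-controlled epoxidation). The facial preference of the 1(10)-alkene in this 4Z macrocycle is inferred from related germacranolides and could be low or reversed. The fallback sets out from 28 and comes back at 29. Ring-conformation control is replaced by reagent control, using the chiral dioxirane from the D-fructose-derived Shi ketone (KHSO5, K2CO3, MeCN/dimethoxymethane/H2O, 0 °C). Its spiro transition state gives the R,R oxirane from E-trisubstituted alkenes, which here is 1R,10R. This fallback makes no new compound (F0).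

**Further compounds**

F1 | step 15 | (1(10)E,3S,4Z,6R,7R,8S)-3-(benzoyloxy)-8-hydroxygermacra-1(10),4,11(13)-trien-12,6-olide | C=C1C(=O)O[C@@H]2/C=C(/C)[C@@H](OC(=O)c3ccccc3)C/C=C(\C)C[C@H](O)[C@@H]12
F2 | step 15 | (1(10)E,3S,4Z,6R,7S)-3-(benzoyloxy)-8-oxogermacra-1(10),4,11(13)-trien-12,6-olide | C=C1C(=O)O[C@@H]2/C=C(/C)[C@@H](OC(=O)c3ccccc3)C/C=C(\C)CC(=O)[C@@H]12
F3 | step 11 | {(5R)-5-[(1Z,3R,5E)-8-(tert-butyldimethylsilyloxy)-3-hydroxy-2,6-dimethylocta-1,5-dien-1-yl]-2-oxo-2,5-dihydrofuran-3-yl}methyl acetate | CC(=O)OCC1=C[C@@H](/C=C(/C)[C@H](O)C/C=C(\C)CCO[Si](C)(C)C(C)(C)C)OC1=O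
F4 | step 11 | {(5R)-5-[(1Z,5E)-8-(tert-butyldimethylsilyloxy)-2,6-dimethyl-3-oxoocta-1,5-dien-1-yl]-2-oxo-2,5-dihydrofuran-3-yl}methyl acetate | CC(=O)OCC1=C[C@@H](/C=C(/C)C(=O)C/C=C(\C)CCO[Si](C)(C)C(C)(C)C)OC1=O
F0 | step 17 | none | none
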